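**Retrosynthetic overview**

1. The (R)-carbinol C–H bond is made last, by a boron-only (oxazaborolidine) catalysed enantioselective reduction of the C4 aryl ketone, so the acid-labile diaryl carbinol is never carried through another step.
2. The exocyclic amidine C–N bond comes from a 2-aminoimidazolyl ketone and preformed N-methylparabanic acid (O-silyl imidate condensation).
3. The imidazole N3–C4 and N1–C5 bonds come from a 2-bromo-1,3-diketone and an N-methylaminopyrimidine: annulation to an imidazo[1,2-a]pyrimidinium salt, then hydrazine excision of the pyrimidine CH carbons, which also frees the phenol.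
4. The 1,3-diketone C–C bond comes from C-acylation of a p-methoxyphenyl methyl ketone with a protected 4-hydroxyphenylacetyl chloride.
5. Ring order: both benzene rings and the dehydrohydantoin arrive preformed; the imidazole is the only ring built (step 2, on a sacrificial pyrimidine), and no ring is formed afterwards.

Assumption: 4-acetoxyphenylacetic acid, N-methylpyrimidin-2-amine and 1-methylparabanic acid are taken as purchasable; all starting materials are achiral, and the target carbinol carbon is (R).

**Step 1**
Reactants: 1 4'-methoxyacetophenone; 2 4-acetoxyphenylacetic acid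
Product: 4 4-[4-(4-methoxyphenyl)-2,4-dioxobutyl]phenyl acetate, via acid chloride 3 (not isolated)
Conditions: 2, (COCl)2, HCONMe2 (cat.), CH2Cl2, 0 °C → rt, evaporate; then 1, MgBr2·OEt2 (2.5 equiv), i-Pr2NEt (3 equiv), CH2Cl2, 0 °C → rt; 1 M HCl work-up
Reagents that add atoms: none
Why: Soft-enolisation C-acylation (a crossed Claisen-type acylation of the magnesium enolate of the only enolisable ketone) delivers the 1,3-diketone as its unreactive magnesium chelate, the aryl acetate being a far weaker acyl donor than acid chloride 3, and no stereocentre is formed.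

**Step 2**
Reactants: 4 4-[4-(4-methoxyphenyl)-2,4-dioxobutyl]phenyl acetate; 5 N-methylpyrimidin-2-amine
Product: 8 [2-amino-5-(4-hydroxybenzyl)-1-methyl-1H-imidazol-4-yl](4-methoxyphenyl)methanone, via bromodiketone 6 (not isolated), via imidazopyrimidinium bromide 7 (not isolated)
Conditions: NBS (1.0 equiv), MeCN, 0 °C → rt; then 5 (1.1 equiv), 80 °C; then N2H4·H2O (6 equiv), 60 °C
Reagents that add atoms: none
Why: NBS brominates the doubly activated C2 of the diketone, the ring nitrogen of 5 displaces bromide (Hantzsch-type annulation) and its NHMe group condenses with the more electrophilic aliphatic carbonyl rather than the deactivated anisoyl carbonyl, so that N-methyl ends up beside the benzyl-bearing carbon and the aroyl group sits on C4, after which hydrazine excises the three pyrimidine CH carbons as pyrazole (aminopyrimidine unmasking of a 2-aminoimidazole) and cleaves the aryl acetate; the CHBr carbon of 6 is racemic and enolisable and becomes sp2 on aromatisation, so no stereocentre results.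

**Step 3**
Reactants: 8 [2-amino-5-(4-hydroxybenzyl)-1-methyl-1H-imidazol-4-yl](4-methoxyphenyl)methanone; 9 1-methylparabanic acid (1-methylimidazolidine-2,4,5-trione)
Product: 11 5-{[5-(4-hydroxybenzyl)-4-(4-methoxybenzoyl)-1-methyl-1H-imidazol-2-yl]amino}-3-methylimidazole-2,4-dione, via O-silyl imidate 10 (not isolated)
Conditions: 9 (3 equiv), N,O-bis(trimethylsilyl)acetamide (3 equiv), MeCN, 80 °C, evaporate; then 8, PhMe, 110 °C; MeOH quench
Reagents that add atoms: none
Why: Silylation turns the NH–C4=O lactam of 9 into O-silyl imidate 10, which the 2-amino group attacks by addition–elimination to form the acylamidine (the established naamine-to-naamidine condensation), leaving the deactivated diaryl ketone untouched, with methanol removing silyl groups at the end; no stereocentre is formed.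

**Step 4**
Reactants: 11 5-{[5-(4-hydroxybenzyl)-4-(4-methoxybenzoyl)-1-methyl-1H-imidazol-2-yl]amino}-3-methylimidazole-2,4-dione
Product: 14 5-({5-(4-hydroxybenzyl)-4-[(R)-hydroxy(4-methoxyphenyl)methyl]-1-methyl-1H-imidazol-2-yl}amino)-3-methylimidazole-2,4-dione, via O-boryl ketone 12 (not isolated), via bis-O-boryl carbinol 13 (not isolated)
Conditions: catecholborane (1.1 equiv), CH2Cl2/THF 4:1, 0 °C, 20 min; then (3aS)-1-methyl-3,3-diphenyltetrahydro-1H,3H-pyrrolo[1,2-c][1,3,2]oxazaborole (20 mol %), catecholborane (2 equiv), −40 → −20 °C; MeOH, then aq. NaHCO3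
Reagents that add atoms: none
Why: Proposed new method: oxazaborolidine (Corey–Bakshi–Shibata type) catalysed catecholborane reduction, not yet shown for an unprotected 2-(acylamidino)imidazol-4-yl aryl ketone, run with the phenol masked in the flask as its catecholboryl ether; the push–pull carbonyl is the most Lewis-basic ketone site and binds the ring boron of the catalyst through the oxygen lone pair on the anisyl side, because the lone pair on the imidazole side is screened by the C5 benzyl group of the coplanar imidazole, so the imidazolyl behaves as the large and the p-anisyl as the small group (the same sense by which this catalyst enantiomer turns acetophenone into (R)-1-phenylethanol) and the nitrogen-bound catecholborane transfers hydride within the six-membered assembly to the Si face, giving the (R)-carbinol, while catecholborane at −40 °C leaves the acylamidine and imide carbonyls alone; the closest known reaction type is the same catalyst/catecholborane reduction of electronically or ortho-differentiated benzophenones and aryl heteroaryl ketones.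

**Compound list**

1 | 4'-methoxyacetophenone | COc1ccc(C(C)=O)cc1 | starting material
2 | 4-acetoxyphenylacetic acid | CC(=O)Oc1ccc(CC(=O)O)cc1 | starting material
3 | 4-acetoxyphenylacetyl chloride | CC(=O)Oc1ccc(CC(=O)Cl)cc1 | intermediate (not isolated)
4 | 4-[4-(4-methoxyphenyl)-2,4-dioxobutyl]phenyl acetate | COc1ccc(C(=O)CC(=O)Cc2ccc(OC(C)=O)cc2)cc1 | intermediate
5 | N-methylpyrimidin-2-amine | CNc1ncccn1 | starting material
6 | 4-[3-bromo-4-(4-methoxyphenyl)-2,4-dioxobutyl]phenyl acetate (racemic, enolisable CHBr carbon) | COc1ccc(C(=O)C(Br)C(=O)Cc2ccc(OC(C)=O)cc2)cc1 | intermediate (not isolated)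
7 | 2-(4-acetoxybenzyl)-3-(4-methoxybenzoyl)-1-methylimidazo[1,2-a]pyrimidin-1-ium bromide | C[n+]1c(Cc2ccc(OC(C)=O)cc2)c(C(=O)c2ccc(OC)cc2)n2cccnc12.[Br-] | intermediate (not isolated)
8 | [2-amino-5-(4-hydroxybenzyl)-1-methyl-1H-imidazol-4-yl](4-methoxyphenyl)methanone | COc1ccc(C(=O)c2nc(N)n(C)c2Cc2ccc(O)cc2)cc1 | intermediate
9 | 1-methylparabanic acid (1-methylimidazolidine-2,4,5-trione) | CN1C(=O)NC(=O)C1=O | starting material
10 | 1-methyl-4-(trimethylsilyloxy)-1H-imidazole-2,5-dione | CN1C(=O)N=C(O[Si](C)(C)C)C1=O | intermediate (not isolated)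
11 | 5-{[5-(4-hydroxybenzyl)-4-(4-methoxybenzoyl)-1-methyl-1H-imidazol-2-yl]amino}-3-methylimidazole-2,4-dione | COc1ccc(C(=O)c2nc(NC3=NC(=O)N(C)C3=O)n(C)c2Cc2ccc(O)cc2)cc1 | intermediate
12 | ketone 11 with the phenol oxygen bonded to a 1,3,2-benzodioxaborol-2-yl group | COc1ccc(C(=O)c2nc(NC3=NC(=O)N(C)C3=O)n(C)c2Cc2ccc(OB3Oc4ccccc4O3)cc2)cc1 | intermediate (not isolated)
13 | (R)-carbinol with both the carbinol oxygen and the phenol oxygen bonded to 1,3,2-benzodioxaborol-2-yl groups | COc1ccc([C@@H](OB2Oc3ccccc3O2)c2nc(NC3=NC(=O)N(C)C3=O)n(C)c2Cc2ccc(OB3Oc4ccccc4O3)cc2)cc1 | intermediate (not isolated)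
14 | 5-({5-(4-hydroxybenzyl)-4-[(R)-hydroxy(4-methoxyphenyl)methyl]-1-methyl-1H-imidazol-2-yl}amino)-3-methylimidazole-2,4-dione | COc1ccc([C@@H](O)c2nc(NC3=NC(=O)N(C)C3=O)n(C)c2Cc2ccc(O)cc2)cc1 | target

**Step count and risks**

Total step count: 4. Longest linear sequence: 4 steps (1 or 2 → 4 → 8 → 11 → 14).

Three steps most likely to fail:

Step 2 (one-pot bromination, annulation and hydrazinolysis). The weak points are bromine transfer from 6 to 5, condensation at the wrong carbonyl, and hydrazone formation at the aroyl group. The fallback sets out from 4 and comes back at 8. Brominate 4 with NBS in MeCN and isolate 6. Heat 6 with pyrimidin-2-amine and NaHCO3 in EtOH at 80 °C to give the neutral, chromatographable 2-(4-acetoxybenzyl)-3-(4-methoxybenzoyl)imidazo[1,2-a]pyrimidine F1, whose regiochemistry is confirmed by HMBC before going on. Methylate the basic N1 with MeOTf in CH2Cl2 at 0 °C to give 2-(4-acetoxybenzyl)-3-(4-methoxybenzoyl)-1-methylimidazo[1,2-a]pyrimidin-1-ium triflate F2. Cleave F2 with N2H4·H2O in MeCN at 40–60 °C to reach 8. The change is that the ring is closed with the primary aminopyrimidine and the N-methyl bond is made afterwards by alkylation.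

Step 4 (the proposed new reduction). The weak points are slow turnover on the push–pull ketone, catalyst sequestration by the imidazole nitrogen, low or reversed facial selectivity, and ionisation of the boryl ether leading to racemisation or over-reduction. The product is worked up at pH 7 or above and purified on Et3N-deactivated silica; ee is read by chiral SFC, and the sense of induction is checked against the natural product's optical data. The fallback uses known chemistry, sets out from 11 and comes back at 14. NaBH4 with CeCl3·7H2O in MeOH/THF at −40 °C (Luche reduction, selective for the ketone) gives racemic 5-({5-(4-hydroxybenzyl)-4-[hydroxy(4-methoxyphenyl)methyl]-1-methyl-1H-imidazol-2-yl}amino)-3-methylimidazole-2,4-dione F3. Preparative SFC on an amylose tris(3,5-dimethylphenylcarbamate) phase (CO2/MeOH, 0.1 % Et2NH) separates 14 from the (S)-enantiomer of 14 F4.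

Step 3 (amidine condensation). The weak point is the lowered nucleophilicity of the 2-amino group in 8, which is conjugated with the 4-aroyl group, under prolonged heating at 110 °C. The fallback builds the dehydrohydantoin ring stepwise, sets out from 8 and comes back at 11. Ethyl 2-ethoxy-2-iminoacetate with CH3CO2H (cat.) in EtOH at 50 °C gives ethyl 2-{[5-(4-hydroxybenzyl)-4-(4-methoxybenzoyl)-1-methyl-1H-imidazol-2-yl]amino}-2-iminoacetate F5 (Pinner-type amidine synthesis). N-Methyl-1H-imidazole-1-carboxamide (a methyl isocyanate surrogate) and Et3N in MeCN at rt carbamoylate the terminal amidine nitrogen to give ethyl 2-{[5-(4-hydroxybenzyl)-4-(4-methoxybenzoyl)-1-methyl-1H-imidazol-2-yl]amino}-2-[(methylcarbamoyl)imino]acetate F6, which is not isolated. DBU at 60 °C closes the urea NHMe onto the ester (hydantoin-type ureide–ester cyclisation) to give 11.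

**Further compounds**

F1 | step 2 | 2-(4-acetoxybenzyl)-3-(4-methoxybenzoyl)imidazo[1,2-a]pyrimidine | CC(=O)Oc1ccc(Cc2nc3ncccn3c2C(=O)c2ccc(OC)cc2)cc1
F2 | step 2 | 2-(4-acetoxybenzyl)-3-(4-methoxybenzoyl)-1-methylimidazo[1,2-a]pyrimidin-1-ium triflate | C[n+]1c(Cc2ccc(OC(C)=O)cc2)c(C(=O)c2ccc(OC)cc2)n2cccnc12.[O-]S(=O)(=O)C(F)(F)F
F3 | step 4 | racemic 5-({5-(4-hydroxybenzyl)-4-[hydroxy(4-methoxyphenyl)methyl]-1-methyl-1H-imidazol-2-yl}amino)-3-methylimidazole-2,4-dione | COc1ccc(C(O)c2nc(NC3=NC(=O)N(C)C3=O)n(C)c2Cc2ccc(O)cc2)cc1
F4 | step 4 | (S)-enantiomer of 14 | COc1ccc([C@H](O)c2nc(NC3=NC(=O)N(C)C3=O)n(C)c2Cc2ccc(O)cc2)cc1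
F5 | step 3 | ethyl 2-{[5-(4-hydroxybenzyl)-4-(4-methoxybenzoyl)-1-methyl-1H-imidazol-2-yl]amino}-2-iminoacetate | CCOC(=O)C(=N)Nc1nc(C(=O)c2ccc(OC)cc2)c(Cc2ccc(O)cc2)n1C
F6 | step 3 | ethyl 2-{[5-(4-hydroxybenzyl)-4-(4-methoxybenzoyl)-1-methyl-1H-imidazol-2-yl]amino}-2-[(methylcarbamoyl)imino]acetate | CCOC(=O)C(=NC(=O)NC)Nc1nc(C(=O)c2ccc(OC)cc2)c(Cc2ccc(O)cc2)n1C
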